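# Total synthesis proposal for the target (18)

## Analysis of the target

Indene numbering is used throughout: C1(Me)–C2–C3(Me)–C3a–C4(Et, side chain)–C5(Ph)–C6=C7(Et)–C7a. The face of the bicycle that carries the C4 ethyl group is called β.

- Compound 18 is a trans-fused 2,3,3a,4,5,7a-hexahydro-1H-indene. The cyclohexene ring C3a–C4–C5–C6=C7–C7a shares the C3a–C7a bond with the cyclopentane ring C1–C2–C3–C3a–C7a.
- The SMILES decodes as 4β-ethyl, 4α-(E)-2-carboxyprop-1-enyl, 5β-phenyl, 3aβ-H, 7aα-H, 1β-methyl and 3α-methyl. This corresponds to (1R,3R,3aR,4S,5S,7aR).
- The phenyl group and the side chain are therefore trans-diaxial.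
- Each methyl group is trans to the neighbouring ring-fusion hydrogen. C1-Me is thus cis to C7 and C3-Me is cis to C4, which is the more crowded, pseudo-axial arrangement. Equilibration cannot set these centres; they need kinetic or stereospecific control.
- C4 is an all-carbon quaternary centre wedged between two tertiary stereocentres, C5 and C3a.
- Three sites are sensitive. C5–H is both allylic and benzylic, so the C6=C7 alkene can slip into conjugation with the phenyl ring. C7a is epimerisable whenever C7 is a carbonyl. The aldehyde precursor of the side chain is neopentyl and hindered.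
- The feature exploited is the substitution pattern of the six-membered ring. Every ring carbon is substituted, C4 bears a carbonyl-derived carbon, and C4 lies para to the sp2 carbon C7. C5 and C3a are the two "ortho" neighbours of C4.
- That is the pattern of a 4,4-disubstituted cyclohexa-2,5-dienone, which is a dearomatised benzoic acid derivative. In such a dienone C4 is prochiral and its two enone arms are enantiotopic.

## Retrosynthetic reasoning

**Side chain (C4–CH=C).** Compound 18 comes from ester 17 by saponification. Ester 17 comes from the neopentyl aldehyde 16 by an E-selective Wittig olefination. Aldehyde 16 is traced through alcohol 15 to the tertiary carboxamide 14. Keeping the C1 unit on C4 as an amide until this point is deliberate. The same group is needed earlier as activator, steric shield and directing group.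

**C7–ethyl bond and the C6=C7 alkene.** Compound 14 is cut at the C7–CH2CH3 bond to the enol triflate 13, and from there to ketone 11. A regiodefined enolate towards C6 fixes the alkene position. This avoids an elimination that could also give the C7=C7a or exocyclic isomers.

**C1 and C7a (two C–H bonds).** Ketone 11 is traced to the tetrasubstituted enone 10. One syn addition of H2 to C7a=C1 from the α face sets both centres. It places C1-Me cis to C7 and gives the trans ring fusion. The axial α-carboxamide on C4 lies 1,3-diaxial to C7a, so it can direct the metal to that face.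

**C1–C7a bond (five-membered ring).** Enone 10 is opened to the 1,6-diketone 9. The forward reaction is an intramolecular aldol condensation. It creates no stereocentre and has only one productive mode.

**C3–CH3, C2–C3 and C3a–C3.**
- Diketone 9 is cut at the C3–CH3 bond to the side-chain enone 8.
- Enone 8 is cut at its alkene to the vinyl ketone 7 (cross metathesis).
- Ketone 7 is cut at C3a–C3 to enone 5 (conjugate vinylation).
- The five-ring carbons thus arrive as three cheap pieces, and C3a is set by the existing C5 stereocentre.

**C5–phenyl bond (key disconnection).** Enone 5 is traced to the achiral dienone 4. Cutting here removes both C5 and the stereogenicity of the quaternary C4 in a single stroke. The forward reaction has to choose one of two enantiotopic enone arms and one of two diastereotopic faces.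

**Dearomatisation.** Dienone 4 comes from diene 3 by oxidation of the only CH2 group. Diene 3 comes from the flat, commercial benzamide 1 by Birch reduction–ethylation through enolate 2. All six carbons of the cyclohexene ring of 18, and the carbon that becomes the side-chain CH=, are already present in 1.

## Alternatives that were turned down

**Alternative 1:** the textbook intramolecular Diels–Alder reaction, which forms C4–C5 and C3a–C7a.
- The precursor is the linear tetraenoic acid A1. It needs an (E,E)-styryl diene, a (Z)-configured C3a=C4 dienophile, an (E)-enoate and an anti-1,3-dimethyl unit.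
- The alkene geometries map correctly onto C3a, C4, C5 and C7a. The π-facial choice, however, is made by the two allylic methyl-bearing centres.
- Minimising A1,3 strain against the C7 ethyl group and against the cis-alkenyl group on C4 places both allylic C–H bonds in the alkene planes. Both methyl groups then sit anti to the forming C3a–C7a bond.
- That transition state leads to diastereomer A2, with each methyl cis to its neighbouring ring-fusion hydrogen. Reaching 18 would require both methyl groups in the "inside" positions.
- In addition, A1 needs four stereodefined alkenes, which is a long linear chain synthesis.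

**Alternative 2:** dearomatisation of the whole bicycle.
- Flattening C3a and C7a reveals the locally C2-symmetric (1R,3R)-1,3-dimethylindane ester A3. Birch reduction–ethylation anti to the C3 methyl group would give A4.
- The C4 centre should come out correctly.
- However, A3 is not a cheap arene. It needs two benzylic stereocentres in a trans relationship and a carboxyl group in the hindered peri position.
- The tetrasubstituted C3a=C7a alkene of A4 would later have to take up two hydrogens in a trans sense, each anti to the adjacent methyl group.
- Only an electron-transfer reduction of the derived enone is realistic for such an alkene. Its protonation follows the more stable pyramidal carbanion, which puts the hydrogens cis to the methyl groups.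

**Alternative 3:** Ireland–Claisen rearrangement followed by ring-closing metathesis.
- The C4–C5 bond would be made by [3,3] rearrangement of the cinnamyl ester A5 to acid A6. The C6=C7 bond would then be closed by metathesis.
- The rearrangement is attractive for a hindered bond. It requires, however, a tetrasubstituted ketene acetal whose two carbon substituents (ethyl and a secondary cyclopentyl) are too similar for geometry control. The C4/C5 relationship would therefore be unselective.
- A5 also already contains the four contiguous, contra-steric cyclopentane stereocentres. The hardest part of the problem is only moved into the precursor.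

Key step: step 3

Assumption: the sense of induction of Rh/(S)-BINAP is taken from cyclohex-2-enone (S ligand gives the (S)-3-phenylcyclohexanone topology), and in step 6 the ligand antipode meant is the one that attacks the Si face of C3.

## Route

Step 1
Reactants: 1 1-benzoylpyrrolidine
Product: 3 (1-ethylcyclohexa-2,5-dien-1-yl)(pyrrolidin-1-yl)methanone, via lithium amide enolate 2 (not isolated)
Conditions: Li, NH3(l)/THF, t-BuOH (1 equiv), −78 °C; EtI; NH4Cl
Reagents that add atoms: iodoethane, CCI
Why: Birch reduction–alkylation of a tertiary benzamide: two-electron reduction and para protonation give the cross-conjugated amide enolate 2, which is alkylated at the ipso carbon and so builds the quaternary C4; no stereocentre arises because the ring is still symmetric.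

Step 2
Reactants: 3 (1-ethylcyclohexa-2,5-dien-1-yl)(pyrrolidin-1-yl)methanone
Product: 4 (1-ethyl-4-oxocyclohexa-2,5-dien-1-yl)(pyrrolidin-1-yl)methanone
Conditions: t-BuOOH (70 % aq), Rh2(cap)4 (1 mol %), CH2Cl2, rt
Reagents that add atoms: tert-butyl hydroperoxide, CC(C)(C)OO
Why: Catalytic allylic oxidation of the single, doubly allylic CH2 (future C7) to the cross-conjugated dienone; the quaternary carbon blocks aromatisation and the amide has no α-hydrogen.

Step 3
Reactants: 4 (1-ethyl-4-oxocyclohexa-2,5-dien-1-yl)(pyrrolidin-1-yl)methanone
Product: 5 enone with 4β-ethyl, 4α-(pyrrolidine-1-carbonyl) and 5β-phenyl, i.e. [(1R,6S)-1-ethyl-4-oxo-6-phenylcyclohex-2-en-1-yl](pyrrolidin-1-yl)methanone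
Conditions: PhB(OH)2 (1.5 equiv), [Rh(OH)((S)-binap)]2 (3 mol % Rh), dioxane/H2O 10:1, 35 °C
Reagents that add atoms: phenylboronic acid, OB(O)c1ccccc1
Why: Hayashi–Miyaura 1,4-addition used as a desymmetrisation: boron-to-rhodium transmetalation gives Ph–Rh, one enone arm binds and inserts to give an oxa-π-allyl rhodium species, and water releases the ketone and regenerates Rh–OH. The closest known reaction types are the Rh/BINAP arylation of cyclohexenones and the catalytic asymmetric conjugate addition to prochiral 4,4-disubstituted cyclohexa-2,5-dienones. The step closes no ring; it forms the hindered C5–Ph bond and turns an achiral, flat-ring-derived compound into one with two adjacent stereocentres. The face is chosen by the substrate: the twisted tertiary amide on C4 is much larger than ethyl and shields the α face of both arms, so phenyl enters β, cis to ethyl. The arm is chosen by the catalyst: of the two β-face approaches only one has the enone enantioface that (S)-BINAP accepts, and this fixes C5 as S and at the same moment makes the quaternary C4 stereogenic with the required configuration. Mono-addition is secured because the remaining enone of 5 has a β-carbon flanked by a quaternary and now more crowded environment. 1,2-Addition and Heck-type products are not expected under protic Rh(I) conditions.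

Step 4
Reactants: 5 enone (4β-Et, 4α-amide, 5β-Ph)
Product: 7 3aα-vinyl ketone (3aβ-H, 4β-Et, 4α-amide, 5β-Ph; C7 ketone), via trimethylsilyl enol ether 6 (not isolated)
Conditions: CH2=CHMgBr, CuBr·SMe2 (20 mol %), TMSCl, HMPA, THF, −78 °C; then 1 M HCl, THF, 0 °C
Reagents that add atoms: vinylmagnesium bromide, C=C[Mg]Br; chlorotrimethylsilane, C[Si](C)(C)Cl (its atoms stay only in 6)
Why: Silyl-accelerated copper-catalysed conjugate addition, suited to neopentyl β-carbons; in the reactive half-chair phenyl is pseudo-equatorial and ethyl axial, so axial attack comes anti to ethyl and trans to the C5 phenyl (the 3,5-trans rule), whereas the other half-chair would need attack syn-axial to phenyl; this sets C3a.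

Step 5
Reactants: 7 3aα-vinyl ketone
Product: 8 (E)-enone, the vinyl group extended to (E)-CH=CH–C(O)CH3 (C3=C2–C1(=O)–CH3)
Conditions: methyl vinyl ketone (5 equiv), Hoveyda–Grubbs II (5 mol %), CH2Cl2, 40 °C
Reagents that add atoms: methyl vinyl ketone, C=CC(C)=O
Why: Cross metathesis of a monosubstituted, α-branched alkene with an electron-poor partner is selective for the E cross product; ketone and tertiary amide are tolerated and no stereocentre is touched.

Step 6
Reactants: 8 (E)-enone
Product: 9 1,6-diketone with the C3 methyl group in place (C3 configured as in 18)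
Conditions: Me2Zn, (CuOTf)2·C6H6 (2.5 mol %), chiral dipeptide Schiff-base aryl phosphine ligand (6 mol %), toluene, −20 °C; aq NH4Cl
Reagents that add atoms: dimethylzinc, C[Zn]C
Why: Copper-catalysed asymmetric conjugate addition of a dialkylzinc to an acyclic aliphatic enone; Me2Zn leaves the ring ketone and the amide alone, and the catalyst delivers methyl to the Si face of C3; catalyst control is chosen because the substrate's own Felkin–Anh-type preference (C4 anti, C7a inside) points to the other face.

Step 7
Reactants: 9 1,6-diketone
Product: 10 bicyclic tetrasubstituted enone (C7=O, C7a=C1(CH3); 3α-Me, 3aβ-H, 4β-Et, 4α-amide, 5β-Ph)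
Conditions: KOH, MeOH, 0 → 40 °C
Reagents that add atoms: none
Why: Intramolecular aldol condensation (5-enolexo-exo-trig) of C7a onto the side-chain ketone C1; the alternative attack of C2 on C7 gives a bridged aldol that cannot dehydrate (bridgehead alkene) and reverts, and all other modes would be seven-membered; C3 and C3a are not acidic.

Step 8
Reactants: 10 bicyclic tetrasubstituted enone
Product: 11 trans-hydrindanone (1β-Me, 3α-Me, 3aβ-H, 7aα-H, 4β-Et, 4α-amide, 5β-Ph; C7=O)
Conditions: H2 (50 bar), [Ir(cod)(PCy3)(py)]BArF (10 mol %), CH2Cl2, rt
Reagents that add atoms: none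
Why: Carboxamide-directed homogeneous hydrogenation with a Crabtree-type cation: in 10 the C3a–C3 bond is pseudo-equatorial, so the C4 amide is axial on the α face and 1,3-diaxial to C7a; its carbonyl oxygen binds iridium and both hydrogens are delivered syn to the α face of C7a=C1, giving 7aα-H (trans fusion) and 1α-H (1β-methyl, cis to C7) in one step; undirected reduction of a tetrasubstituted enone is slow, and the neutral medium does not epimerise C7a.

Step 9
Reactants: 11 trans-hydrindanone
Product: 13 enol triflate (C7–OTf, C6=C7), via potassium enolate 12 (not isolated)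
Conditions: KHMDS, THF, −78 °C; PhNTf2, −78 → 0 °C
Reagents that add atoms: N-phenylbis(trifluoromethanesulfonimide), O=S(=O)(N(c1ccccc1)S(=O)(=O)C(F)(F)F)C(F)(F)F
Why: Irreversible kinetic deprotonation takes a C6 methylene proton rather than the tertiary, shielded C7a–H; O-triflation freezes the alkene position and removes the possibility of epimerisation at C7a.

Step 10
Reactants: 13 enol triflate
Product: 14 7-ethyl alkene, [4,7-diethyl-1,3-dimethyl-5-phenyl-hexahydroinden-4-yl](pyrrolidin-1-yl)methanone, all six stereocentres as in 18
Conditions: EtMgBr, Fe(acac)3 (5 mol %), THF/NMP, −20 °C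
Reagents that add atoms: ethylmagnesium bromide, CC[Mg]Br
Why: Iron-catalysed Kumada-type coupling of alkenyl triflates with alkyl Grignard reagents is fast at low temperature, is not troubled by β-hydride elimination and outruns attack on the hindered tertiary amide; the alkene position is retained.

Step 11
Reactants: 14 7-ethyl alkene amide
Product: 15 primary alcohol (C4α-CH2OH)
Conditions: LiH2NBH3 (from BH3·NH3 and n-BuLi), THF, 0 → 40 °C; 1 M HCl
Reagents that add atoms: none
Why: Lithium amidotrihydroborate reduces tertiary amides, including α-quaternary ones, to primary alcohols with C–N cleavage; the trisubstituted alkene is inert and no stereocentre is adjacent to an acidic site.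

Step 12
Reactants: 15 primary alcohol
Product: 16 aldehyde (C4α-CHO)
Conditions: Dess–Martin periodinane, CH2Cl2, rt
Reagents that add atoms: none
Why: Mild oxidation of a neopentyl alcohol; the aldehyde has no α-hydrogen and cannot epimerise or enolise.

Step 13
Reactants: 16 aldehyde
Product: 17 ethyl (E)-2-methylprop-2-enoate (ethyl ester of 18)
Conditions: Ph3P=C(CH3)CO2Et, toluene, 110 °C
Reagents that add atoms: ethyl 2-(triphenyl-λ5-phosphanylidene)propanoate, CCOC(=O)C(C)=P(c1ccccc1)(c1ccccc1)c1ccccc1
Why: Wittig olefination with a stabilised, α-branched ylide gives the E trisubstituted enoate (ester trans to the bulky C4 residue); heating compensates for the neopentyl hindrance, and the neutral conditions leave C5–H and the ring alkene untouched.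

Step 14
Reactants: 17 ethyl ester
Product: 18 (E)-3-[(1R,3R,3aR,4S,5S,7aR)-4,7-diethyl-1,3-dimethyl-5-phenyl-2,3,3a,4,5,7a-hexahydro-1H-inden-4-yl]-2-methylprop-2-enoic acid
Conditions: LiOH, THF/MeOH/H2O, 50 °C; then 1 M HCl
Reagents that add atoms: lithium hydroxide, [Li+].[OH-]
Why: Saponification of an α,β-unsaturated ester that has no γ-hydrogen (C4 is quaternary), so neither deconjugation nor E/Z scrambling is available.

## Compound list

1 | 1-benzoylpyrrolidine | O=C(c1ccccc1)N1CCCC1 | starting material
2 | lithium enolate of the 1,4-dihydrobenzamide | [Li+].[O-]C(N1CCCC1)=C1C=CCC=C1 | intermediate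
3 | (1-ethylcyclohexa-2,5-dien-1-yl)(pyrrolidin-1-yl)methanone | CCC1(C(=O)N2CCCC2)C=CCC=C1 | intermediate
4 | (1-ethyl-4-oxocyclohexa-2,5-dien-1-yl)(pyrrolidin-1-yl)methanone | CCC1(C(=O)N2CCCC2)C=CC(=O)C=C1 | intermediate
5 | enone, 4β-Et, 4α-amide, 5β-Ph | O=C1C[C@@H](c2ccccc2)[C@@](C(=O)N3CCCC3)(CC)C=C1 | intermediate
6 | trimethylsilyl enol ether of 7 | C[Si](C)(C)OC=1C[C@@H](c2ccccc2)[C@@](C(=O)N3CCCC3)(CC)[C@H](C=C)C=1 | intermediate
7 | 3aα-vinyl ketone | O=C1C[C@@H](c2ccccc2)[C@@](C(=O)N3CCCC3)(CC)[C@@H](C1)C=C | intermediate
8 | side-chain (E)-enone | O=C1C[C@@H](c2ccccc2)[C@@](C(=O)N3CCCC3)(CC)[C@@H](C1)/C=C/C(C)=O | intermediate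
9 | 1,6-diketone with C3 methyl | O=C1C[C@@H](c2ccccc2)[C@@](C(=O)N3CCCC3)(CC)[C@@H](C1)[C@H](C)CC(C)=O | intermediate
10 | bicyclic tetrasubstituted enone | O=C1C[C@@H](c2ccccc2)[C@@](C(=O)N3CCCC3)(CC)[C@H]2C1=C(C)C[C@H]2C | intermediate
11 | trans-hydrindanone | O=C1C[C@@H](c2ccccc2)[C@@](C(=O)N3CCCC3)(CC)[C@H]2[C@H]1[C@H](C)C[C@H]2C | intermediate
12 | potassium C6=C7 enolate of 11 | [K+].[O-]C1=C[C@@H](c2ccccc2)[C@@](C(=O)N3CCCC3)(CC)[C@H]2[C@H]1[C@H](C)C[C@H]2C | intermediate
13 | enol triflate | O=S(=O)(OC1=C[C@@H](c2ccccc2)[C@@](C(=O)N3CCCC3)(CC)[C@H]2[C@H]1[C@H](C)C[C@H]2C)C(F)(F)F | intermediate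
14 | 7-ethyl alkene amide | CCC1=C[C@@H](c2ccccc2)[C@@](C(=O)N3CCCC3)(CC)[C@H]2[C@H]1[C@H](C)C[C@H]2C | intermediate
15 | primary alcohol | CCC1=C[C@@H](c2ccccc2)[C@@](CO)(CC)[C@H]2[C@H]1[C@H](C)C[C@H]2C | intermediate
16 | aldehyde | CCC1=C[C@@H](c2ccccc2)[C@@](C=O)(CC)[C@H]2[C@H]1[C@H](C)C[C@H]2C | intermediate
17 | ethyl ester of 18 | CCC1=C[C@@H](c2ccccc2)[C@@](/C=C(\C)C(=O)OCC)(CC)[C@H]2[C@H]1[C@H](C)C[C@H]2C | intermediate
18 | (E)-3-[(1R,3R,3aR,4S,5S,7aR)-4,7-diethyl-1,3-dimethyl-5-phenyl-2,3,3a,4,5,7a-hexahydro-1H-inden-4-yl]-2-methylprop-2-enoic acid | CCC1=C[C@@H](c2ccccc2)[C@@](/C=C(\C)C(=O)O)(CC)[C@H]2[C@H]1[C@H](C)C[C@H]2C | target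

## Step count and least certain steps

Total step count: 14. Longest linear sequence: 14 (fully linear from 1).

**Step 3 (key step).**
- *What may go wrong:* the crowded dienone may insert slowly, so that protodeboronation of the boronic acid competes. The discrimination between the ethyl face and the amide face may also be incomplete. Because the catalyst accepts the same enone enantioface on the α side of the other arm, this would appear as loss of diastereoselectivity rather than of enantiopurity.
- *Fallback:* separate the two tasks, setting out from 4 and returning at 5.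
  - A catalytic asymmetric conjugate reduction (copper hydride with a chiral bisphosphine, or an ene-reductase) removes one enone arm and fixes C4, giving the 4,4-disubstituted cyclohexenone F1.
  - Ph2CuLi then adds anti to the amide to give the saturated ketone F2.
  - Kinetic silylation towards the less hindered C7a methylene gives the silyl enol ether F3.
  - Saegusa oxidation with Pd(OAc)2 restores the C3a=C7a enone of 5.

**Step 6.**
- *What may go wrong:* catalyst and substrate preferences are opposed. The γ-branched, bulky enone may fit the chiral pocket poorly, which would erode facial selectivity at C3.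
- *Fallback:* reverse the roles of the two substituents on C3 so that the substrate's own Felkin–Anh preference becomes productive. It sets out from 7 and returns at 9.
  - Cross metathesis of 7 with phenyl vinyl sulfone gives the (E)-vinyl sulfone F4.
  - Base-mediated Michael addition of tert-butyl acetoacetate brings in C2, C1 and the C1 methyl carbon, anti to C4, and gives adduct F5.
  - Trifluoroacetic acid removes the ester by decarboxylation to give the sulfonyl diketone F6.
  - Buffered sodium amalgam cleaves the sulfone, so that the former acceptor carbon is left as the C3 methyl group of 9.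

**Step 8.**
- *What may go wrong:* the tetrasubstituted, conjugated alkene may bind the iridium cation too weakly, in particular with the α-oriented C3 methyl group nearby. Catalyst deactivation could then outrun turnover.
- *Fallback:* bring in the C1 methyl group as a nucleophile instead of hydrogen. It sets out from 7 and returns at 11.
  - Cross metathesis of 7 with crotonaldehyde gives the enal F7.
  - The copper-catalysed methyl addition of step 6 gives the keto aldehyde F8.
  - Aldol condensation gives the trisubstituted enone F9.
  - Me2CuLi adds to C1 from the open β face, anti to the C3 methyl group. The enolate is then protonated kinetically at −78 °C along the axial α trajectory, anti to the new methyl group, to give 11.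

**Step 9.**
- *What may go wrong:* proton exchange between enolate and ketone during deprotonation could epimerise C7a towards the less strained cis-fused series or scramble the enolate position.
- *Fallback:* avoid enolate chemistry, setting out from 11 and returning at 14.
  - Hydrazine converts 11 into the hydrazone F10.
  - Iodine with a guanidine base (Barton vinyl iodide synthesis) gives the less substituted vinyl iodide F11.
  - Negishi coupling with Et2Zn and Pd(dppf)Cl2 gives 14.

**Step 11.**
- *What may go wrong:* the axial, α-quaternary amide may be attacked only slowly. The intermediate hemiaminal may also collapse with C–O instead of C–N cleavage, which would give the tertiary amine.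
- *Fallback:* change the reaction type. Hydrozirconation of the amide carbonyl of 14 with Cp2Zr(H)Cl, followed by hydrolysis on silica, gives aldehyde 16 directly. This bypasses 15 and makes no new compound.

## Further compounds

F1 | step 3 | 4-ethyl-4-(pyrrolidine-1-carbonyl)cyclohex-2-enone, C4 as in 5 | O=C1C=C[C@@](C(=O)N2CCCC2)(CC)CC1
F2 | step 3 | 4β-ethyl-4α-amide-5β-phenylcyclohexanone | O=C1C[C@@H](c2ccccc2)[C@@](C(=O)N3CCCC3)(CC)CC1
F3 | step 3 | trimethylsilyl enol ether of F2 towards C7a | C[Si](C)(C)OC=1C[C@@H](c2ccccc2)[C@@](C(=O)N3CCCC3)(CC)CC=1
F4 | step 6 | (E)-vinyl sulfone from 7 | O=C1C[C@@H](c2ccccc2)[C@@](C(=O)N3CCCC3)(CC)[C@@H](C1)/C=C/S(=O)(=O)c1ccccc1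
F5 | step 6 | acetoacetate Michael adduct (C2 epimers) | O=C1C[C@@H](c2ccccc2)[C@@](C(=O)N3CCCC3)(CC)[C@@H](C1)[C@H](CS(=O)(=O)c1ccccc1)C(C(C)=O)C(=O)OC(C)(C)C
F6 | step 6 | sulfonyl 1,6-diketone | O=C1C[C@@H](c2ccccc2)[C@@](C(=O)N3CCCC3)(CC)[C@@H](C1)[C@H](CS(=O)(=O)c1ccccc1)CC(C)=O
F7 | step 8 | side-chain (E)-enal | O=C1C[C@@H](c2ccccc2)[C@@](C(=O)N3CCCC3)(CC)[C@@H](C1)/C=C/C=O
F8 | step 8 | keto aldehyde with C3 methyl | O=C1C[C@@H](c2ccccc2)[C@@](C(=O)N3CCCC3)(CC)[C@@H](C1)[C@H](C)CC=O
F9 | step 8 | bicyclic trisubstituted enone (C7a=C1–H) | O=C1C[C@@H](c2ccccc2)[C@@](C(=O)N3CCCC3)(CC)[C@H]2C1=CC[C@H]2C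
F10 | step 9 | hydrazone of 11 | NN=C1C[C@@H](c2ccccc2)[C@@](C(=O)N3CCCC3)(CC)[C@H]2[C@H]1[C@H](C)C[C@H]2C
F11 | step 9 | C7 vinyl iodide | IC1=C[C@@H](c2ccccc2)[C@@](C(=O)N3CCCC3)(CC)[C@H]2[C@H]1[C@H](C)C[C@H]2C
F0 | step 11 | none | none
A1 | alternative 1 | (2E,4Z,6R,8R,9E,11E)-4,10-diethyl-2,6,8-trimethyl-12-phenyldodeca-2,4,9,11-tetraenoic acid | c1ccccc1/C=C/C(CC)=C/[C@H](C)C[C@@H](C)/C=C(CC)\C=C(/C)C(=O)O
A2 | alternative 1 | facial diastereomer of 18 (C3a, C4, C5, C7a inverted; methyls cis to the adjacent fusion hydrogens) | CCC1=C[C@H](c2ccccc2)[C@](/C=C(\C)C(=O)O)(CC)[C@@H]2[C@@H]1[C@H](C)C[C@H]2C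
A3 | alternative 2 | methyl (1R,3R)-1,3-dimethyl-2,3-dihydro-1H-indene-4-carboxylate | COC(=O)c1cccc2c1[C@H](C)C[C@H]2C
A4 | alternative 2 | methyl 4β-ethyl-1,3-dimethyl-2,3,4,7-tetrahydro-1H-indene-4-carboxylate | COC(=O)[C@@]1(CC)C=CCC2=C1[C@H](C)C[C@H]2C
A5 | alternative 3 | cinnamyl 2-[2-(but-1-en-2-yl)-3,5-dimethylcyclopentyl]butanoate (ring centres as in 18) | CCC(C(=O)OC/C=C/c1ccccc1)[C@H]1[C@H](C(=C)CC)[C@H](C)C[C@H]1C
A6 | alternative 3 | Ireland–Claisen acid with C4 and C5 as in 18 | C=C[C@@H](c1ccccc1)[C@@](C(=O)O)(CC)[C@H]1[C@H](C(=C)CC)[C@H](C)C[C@H]1C
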